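**Remarks**

- Locants: ring atoms are written A-1 to A-6 and B-1 to B-6 (A-1 and B-1 carry the ether oxygen, A-5 and B-4 the chain). Chain carbons run from C-1 (on B-4) to C-12 (on A-5). Labels without a hyphen (A1, F1 and so on) are compounds.
- Count check: in 12 ring A carries eight CH2 groups plus the CH(SO2Ph)2 carbon (C-12 to C-5, then C-4) and ring B carries C-1 to C-3. Closure at C-3–C-4 therefore gives exactly the twelve-carbon bridge and the 20-membered ring of 17.
- No compound has a permanent stereocentre. 15 is racemic and transient. The (E)-alkene of 4 and 10–13 is the only stereo-element.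

## Structural features

The target is a 20-membered cyclophane in which a 5-alkylresorcinol ring (ring A) and a 5-alkylpyrogallol-type ring (ring B) are joined twice. One link is the diaryl ether oxygen between A-1 and B-1; the other is an unbranched, saturated twelve-carbon chain from B-4 (C-1) to A-5 (C-12). Ring A is bridged meta and ring B para. The free hydroxyls sit at A-3, B-2 and B-6, so the ether oxygen on ring B lies between two oxygen substituents. There is no stereocentre and no alkene, so no stereocentres stand next to each other and nothing stereochemical has to survive to the end. The fragile part is the set of three phenols, above all the electron-rich 2,6-dihydroxyphenyl ether of ring B, which is prone to oxidation and is best kept as methyl ethers until the last step. The real difficulties are closing a large, conformationally unbiased ring against oligomerisation and forming a diaryl ether at a phenol oxygen with two ortho substituents. The key step exploits the fact that B-4, C-1, C-2 and C-3 can be drawn as a 3,5-dioxygenated cinnamyl unit. C-3 then becomes the remote terminus of an aryl-conjugated π-allyl ligand, and C-4 a carbanion stabilised by two phenylsulfonyl groups that are removed afterwards.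

## Logic of the disconnections

**17 ⇒ 16.** The three O–CH3 bonds at A-3, B-2 and B-6 are restored first. This keeps the oxidation-prone triphenol masked through every basic, reductive and metal-mediated step, and two of the three methyl groups arrive with 1 at no cost. The forward step must cleave three aryl methyl ethers, two of them next to the diaryl ether oxygen, without breaking the Ar–O–Ar bond.

**16 ⇒ 14 (through 15).** Two C-4–S bonds are put back on the chain. The bare methylene chain offers no reactivity, whereas a bis-sulfonyl carbon is a soft, acidic carbon nucleophile. The forward step must remove both sulfonyl groups reductively and leave the aryl ethers alone.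

**14 ⇒ 13.** The C-1=C-2 double bond is reintroduced. This turns C-1 to C-3 into an allyl unit conjugated with ring B. The forward step is a plain alkene hydrogenation that must not cleave C–S or C–O bonds.

**13 ⇒ 12.** The C-3–C-4 bond is cut, which opens the 20-membered ring. The cut lies far from both rings and from the crowded ether, joins an unhindered primary allyl terminus to a stabilised carbanion, and gives one acyclic precursor in which electrophile and pronucleophile are already in place. The forward step must close the ring in preference to chain growth and must attack the allyl unit at C-3 and not at C-1.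

**12 ⇒ 11 ⇒ 10.** The carbonate C–O bond is cut and the C-3 oxidation level is raised to an ester. The leaving group is installed last, after all basic steps, so that it never meets a free carbanion before the catalyst does. The forward steps are a 1,2-reduction that must tolerate the acidic C-4–H, and an O-acylation that must not touch it.

**10 ⇒ 4 + 7 (through 9, with 8).** The A-5–C-12 bond between ring A and the chain is cut. The acyclic system falls into an aryl bromide that holds both rings and a nine-carbon chain that already carries the bis-sulfone, so no protecting group and no later activation of the chain end are needed. The forward step is an sp2–sp3 coupling that must proceed in the presence of an acidic C–H and a cinnamate.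

**7 ⇒ 5 + 6.** The C-4–C-5 bond is cut. Both pieces are purchased, and the terminal alkene of 6 is the latent organometallic for the coupling. The forward step is a mono-alkylation that must stop after one alkyl group.

**4 ⇒ 3.** The C-1=C-2 bond is cut. This reduces the cinnamyl unit to an aromatic aldehyde. The forward step must give the (E)-alkene.

**3 ⇒ 1 + 2.** The A-1–O bond is cut. Ring B then comes complete, with both methyl ethers and the aldehyde, from 1, and ring A with one bromine and one boron from 2, so no symmetric dihalide has to be desymmetrised. The forward step must arylate a phenol oxygen flanked by two methoxy groups without consuming the C–Br bond.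

## Other disconnections considered

**Alternative 1:** The cut removes ring A altogether by breaking the A-5–A-6, A-2–A-3, A-1–A-6 and A-3–A-4 bonds. This leaves the diazo enone A2, in which ring B carries a triisopropylsilyl ynol ether on its oxygen (the future A-1 and A-2) and the chain ends in a 2-substituted acryloyl diazomethane (the future A-3 to A-6).

- Forward key step: irradiation expels N2 and Wolff rearrangement gives a vinylketene. The ketene adds across the electron-rich alkyne, and the cyclobutenone opens and recloses by 4π and 6π electrocyclic steps to the silylated phenol A1. Ring A and the macrocycle would appear in one operation. Protodesilylation to the phenol A3 and ether cleavage would finish 17.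
- In favour: the polarity of the ynol ether fixes the 1,3,5-pattern of ring A. The ether oxygen is attached to A-1 before ring A exists, so no hindered diaryl ether coupling is needed; on this point the alternative is better than the chosen plan. No metal and no activating group on the chain is required. Two steps follow the key step where the chosen plan needs three, which is also better.
- Against: the ketene is short-lived and must find an alkyne held some fifteen atoms away. At the dilution a 20-membered ring demands, ketene dimerisation and capture by adventitious nucleophiles are expected to compete, and this benzannulation is normally run concentrated. The hindered aryl ynol ether and the diazo ketone each need several steps, some with hazardous reagents.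
- Comparison: on structure it constructs a benzene ring that can be bought with the right substitution. On mechanism it stakes the ring closure on a cascade of high-energy intermediates, whereas the chosen plan uses a catalytic cycle with a stabilised carbanion. On step economy it is expected to be about equal overall: shorter after the key step, longer before it.

**Alternative 2:** The cut is the O–A-1 bond, with ring A taken back to its dihydro keto form. The precursor is the phenol-tethered 3-chlorocyclohex-2-enone A5.

- Forward key step: under a carbonate base at high dilution the ring B phenoxide adds to the chlorine-bearing carbon and chloride leaves (vinylogous acyl substitution). This gives the racemic macrocyclic 3-aryloxycyclohex-2-enone A4. Dehydrogenative aromatisation to the phenol A3 and ether cleavage would finish 17.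
- In favour: the crowded ether is made without a metal, by attack of the hindered phenoxide on a small and strongly electrophilic sp2 carbon. This is a better answer to the diaryl ether problem than any copper coupling, including step 1 of the chosen plan. No sulfonyl groups are carried, and only two steps follow the key step. The stereocentre at A-5 is erased on aromatisation, so it costs nothing.
- Against: the macrocycle is closed at the most hindered atom of the molecule, whereas the chosen plan closes it at a remote, unhindered carbon. The chloroenone is sensitive to hydrolysis. The 5-substituted cyclohexane-1,3-dione must be built on the end of the chain by a Michael–Claisen sequence. The aromatisation needs oxidising conditions in the presence of the electron-rich ring B.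
- Comparison: on structure it trades a purchased aromatic ring for a carbocycle that must be made and then oxidised. On mechanism it is simpler and metal-free, and is the equal of the chosen plan. On step economy it is expected to be equal or slightly longer.

**Alternative 3:** The cut is the O–B-1 bond. The two ring B hydroxyls are disguised as formyl groups that activate a fluoride. The precursor is the 2-fluoroisophthalaldehyde A7, with the ring A phenol at the other end of the chain.

- Forward key step: the unhindered ring A phenoxide displaces fluoride at B-1 (SNAr) and closes the ring to the dialdehyde A6. A double Dakin-type oxidation (peracid, then cleavage of the formates) would give the diol A8, and cleavage of the single methyl ether would give 17.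
- In favour: intramolecular SNAr is the best-established way to close diaryl ether macrocycles. The nucleophile is unhindered and the electrophile is doubly activated, so on the ether bond and on the macrocyclisation precedent this alternative is the equal of the chosen plan or better. The activating groups become the hydroxyls instead of being discarded, which is better in atom economy than two sulfonyl groups. Only one methyl ether remains to be cleaved.
- Against: the 5-alkyl-2-fluoroisophthalaldehyde must be made, and the chain must be joined to both rings by two separate sp2–sp3 couplings while two aldehydes are carried. The first oxidation must make an aryl group migrate that still bears a second formyl group, so hydride migration to the acid may compete. The pyrogallol-type product is exposed to peroxide.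
- Comparison: on structure it handles the hindered ether well but adds a redox detour on ring B. On mechanism the ring closure is at least as secure as the palladium step. On step economy it is expected to be about equal, with more risk after the ring closure where the chosen plan has routine steps.

Key step: step 7

## Route

**Step 1**
Reactants: 1 syringaldehyde (4-hydroxy-3,5-dimethoxybenzaldehyde); 2 (3-bromo-5-methoxyphenyl)boronic acid
Product: 3 4-(3-bromo-5-methoxyphenoxy)-3,5-dimethoxybenzaldehyde
Conditions: 2 (2 equiv), Cu(OAc)2 (30 mol%), pyridine (3 equiv), 4 Å MS, CH2Cl2, O2 (1 atm), rt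
Reagents that add atoms: none
Why: Chan–Lam–Evans oxidative O-arylation, which joins phenoxide and aryl group on copper at room temperature and is known to tolerate acidic phenols with two ortho substituents (the thyroxine-type ethers). The aldehyde and the C–Br bond are not touched, and because ring A carries one boron and one bromine no dihalide has to be desymmetrised.

**Step 2**
Reactants: 3 4-(3-bromo-5-methoxyphenoxy)-3,5-dimethoxybenzaldehyde
Product: 4 ethyl (E)-3-[4-(3-bromo-5-methoxyphenoxy)-3,5-dimethoxyphenyl]prop-2-enoate
Conditions: (EtO)2P(O)CH2CO2Et, NaH, THF, 0 °C → rt
Reagents that add atoms: triethyl phosphonoacetate CCOC(=O)CP(=O)(OCC)OCC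
Why: Horner–Wadsworth–Emmons olefination of a non-enolisable aromatic aldehyde; the stabilised phosphonate anion should give the (E)-cinnamate under thermodynamic control of the oxaphosphetane.

**Step 3**
Reactants: 5 bis(phenylsulfonyl)methane; 6 8-bromooct-1-ene
Product: 7 9,9-bis(phenylsulfonyl)non-1-ene
Conditions: 5 (1.5 equiv), NaH (1.5 equiv), DMF, 0 °C; then 6, NaI (10 mol%), 70 °C
Reagents that add atoms: none
Why: SN2 C-alkylation of the sodium salt of a bis-sulfone with a primary bromide (iodide catalysis); the excess of 5 and the bulk and lower acidity of 7 should stop the reaction after one alkyl group.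

**Step 4**
Reactants: 7 9,9-bis(phenylsulfonyl)non-1-ene; 8 9-borabicyclo[3.3.1]nonane (9-BBN); 4 ethyl (E)-3-[4-(3-bromo-5-methoxyphenoxy)-3,5-dimethoxyphenyl]prop-2-enoate
Product: 10 ethyl (E)-3-[4-[3-[9,9-bis(phenylsulfonyl)nonyl]-5-methoxyphenoxy]-3,5-dimethoxyphenyl]prop-2-enoate, via alkylborane 9 (not isolated)
Conditions: 7 (1.3 equiv), 9-BBN (1.3 equiv), THF, rt; then 4, PdCl2(dppf) (5 mol%), aq. K3PO4 (4 equiv), DMF, 60 °C
Reagents that add atoms: none
Why: Anti-Markovnikov hydroboration of the terminal alkene followed by B-alkyl Suzuki–Miyaura coupling with the aryl bromide, in which the dppf ligand suppresses β-hydride elimination. The cinnamate is a poor acceptor for the hindered tertiary bis-sulfonyl anion, and the aqueous base destroys any remaining B–H before the ester is added.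

**Step 5**
Reactants: 10 ethyl (E)-3-[4-[3-[9,9-bis(phenylsulfonyl)nonyl]-5-methoxyphenoxy]-3,5-dimethoxyphenyl]prop-2-enoate
Product: 11 (E)-3-[4-[3-[9,9-bis(phenylsulfonyl)nonyl]-5-methoxyphenoxy]-3,5-dimethoxyphenyl]prop-2-en-1-ol
Conditions: i-Bu2AlH (4 equiv), CH2Cl2, −78 → 0 °C; aq. KNaC4H4O6
Reagents that add atoms: none
Why: 1,2-Reduction of an α,β-unsaturated ester to the allylic alcohol by i-Bu2AlH; the extra equivalents allow for loss of one hydride to the acidic C-4–H, which is restored on work-up, and sulfones are inert at this temperature.

**Step 6**
Reactants: 11 (E)-3-[4-[3-[9,9-bis(phenylsulfonyl)nonyl]-5-methoxyphenoxy]-3,5-dimethoxyphenyl]prop-2-en-1-ol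
Product: 12 (E)-3-[4-[3-[9,9-bis(phenylsulfonyl)nonyl]-5-methoxyphenoxy]-3,5-dimethoxyphenyl]prop-2-enyl methyl carbonate
Conditions: ClCO2Me (1.5 equiv), pyridine (3 equiv), CH2Cl2, 0 °C
Reagents that add atoms: methyl chloroformate COC(=O)Cl
Why: O-Acylation of a primary allylic alcohol with a chloroformate; pyridine is far too weak a base to deprotonate the bis-sulfone, so the carbon acid stays untouched until the catalyst is present.

**Step 7**
Reactants: 12 (E)-3-[4-[3-[9,9-bis(phenylsulfonyl)nonyl]-5-methoxyphenoxy]-3,5-dimethoxyphenyl]prop-2-enyl methyl carbonate
Product: 13 macrocyclic (E)-C-1=C-2 styrene with C-4(SO2Ph)2 (20-membered ring; methyl ethers at A-3/B-2/B-6)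
Conditions: Pd(PPh3)4 (10 mol%), THF, 65 °C, 12 added by syringe pump over 12 h (final 2 mM)
Reagents that add atoms: none
Why: Zerovalent palladium coordinates the alkene of 12 and ionises the allylic C–O bond, giving the syn aryl-substituted π-allyl complex of divalent palladium while the methyl carbonate anion loses CO2 to methoxide. Methoxide removes the C-4 proton, by far the most acidic in the molecule, so the carbanion is formed only after ionisation and only in catalytic amount. The stabilised carbanion attacks the allyl ligand at C-3 on the face opposite to the metal, which forms the C-3–C-4 bond and returns zerovalent palladium. The closest known reaction type is the Tsuji–Trost macrocyclisation of tethered bis(phenylsulfonyl)methyl pronucleophiles onto allylic carbonates or acetates under neutral conditions. The ring closes in the 20-membered mode with the C-1=C-2 alkene inside the ring; attack at C-1 would give an 18-membered ring with a pendant vinyl group and is disfavoured by loss of conjugation with ring B, by the bulk of the tertiary carbanion and by the preference of PPh3-ligated palladium for the less substituted terminus. No stereocentre is formed, since C-4 carries two identical sulfonyl groups, and the (E)-geometry follows from the syn π-allyl complex. The selectivity that matters is ring closure against oligomerisation, which rests on slow addition into dilute catalyst so that each ionised molecule can cyclise before it meets another.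

**Step 8**
Reactants: 13 macrocyclic (E)-C-1=C-2 styrene with C-4(SO2Ph)2
Product: 14 saturated macrocycle with C-4(SO2Ph)2 (methyl ethers at A-3/B-2/B-6)
Conditions: H2 (1 atm), 10% Pd/C, EtOAc–EtOH, rt
Reagents that add atoms: none
Why: Heterogeneous hydrogenation of a 1,2-disubstituted styrene; sulfones, aryl methyl ethers and the diaryl ether are inert under these conditions.

**Step 9**
Reactants: 14 saturated macrocycle with C-4(SO2Ph)2
Product: 16 sulfone-free macrocyclic trimethyl ether, via monosulfone 15 (not isolated)
Conditions: Mg turnings (30 equiv), MeOH–THF 3:1, rt → 50 °C
Reagents that add atoms: none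
Why: Reductive desulfonylation by single-electron transfer from magnesium in methanol, a standard way to take a geminal bis-sulfone to CH2. The first C–S bond cleaves easily to an α-sulfonyl carbanion that methanol protonates, and the second is cleaved in the same flask on warming.

**Step 10**
Reactants: 16 sulfone-free macrocyclic trimethyl ether
Product: 17 target CNP0314249.0 (hydroxyls at A-3, B-2 and B-6)
Conditions: BBr3 (6 equiv), CH2Cl2, −78 °C → rt; then MeOH, H2O
Reagents that add atoms: none
Why: Lewis-acid cleavage of aryl methyl ethers by BBr3 (bromide attacks the methyl group of the boron-complexed ether); the diaryl ether has no sp3 carbon on oxygen and should survive, and the sensitive triphenol is released only in the last step.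

## Compound list

1 | syringaldehyde | COc1cc(C=O)cc(OC)c1O | starting material
2 | (3-bromo-5-methoxyphenyl)boronic acid | COc1cc(Br)cc(B(O)O)c1 | starting material
3 | 4-(3-bromo-5-methoxyphenoxy)-3,5-dimethoxybenzaldehyde | COc1cc(C=O)cc(OC)c1Oc1cc(Br)cc(OC)c1 | intermediate
4 | ethyl (E)-3-[4-(3-bromo-5-methoxyphenoxy)-3,5-dimethoxyphenyl]prop-2-enoate | CCOC(=O)/C=C/c1cc(OC)c(Oc2cc(Br)cc(OC)c2)c(OC)c1 | intermediate
5 | bis(phenylsulfonyl)methane | O=S(=O)(CS(=O)(=O)c1ccccc1)c1ccccc1 | starting material
6 | 8-bromooct-1-ene | C=CCCCCCCBr | starting material
7 | 9,9-bis(phenylsulfonyl)non-1-ene | C=CCCCCCCC(S(=O)(=O)c1ccccc1)S(=O)(=O)c1ccccc1 | intermediate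
8 | 9-borabicyclo[3.3.1]nonane (9-BBN) | B1C2CCCC1CCC2 | starting material
9 | 9-[9,9-bis(phenylsulfonyl)nonyl]-9-borabicyclo[3.3.1]nonane | O=S(=O)(c1ccccc1)C(CCCCCCCCB1C2CCCC1CCC2)S(=O)(=O)c1ccccc1 | intermediate (not isolated)
10 | ethyl (E)-3-[4-[3-[9,9-bis(phenylsulfonyl)nonyl]-5-methoxyphenoxy]-3,5-dimethoxyphenyl]prop-2-enoate | CCOC(=O)/C=C/c1cc(OC)c(Oc2cc(OC)cc(CCCCCCCCC(S(=O)(=O)c3ccccc3)S(=O)(=O)c3ccccc3)c2)c(OC)c1 | intermediate
11 | (E)-3-[4-[3-[9,9-bis(phenylsulfonyl)nonyl]-5-methoxyphenoxy]-3,5-dimethoxyphenyl]prop-2-en-1-ol | OC/C=C/c1cc(OC)c(Oc2cc(OC)cc(CCCCCCCCC(S(=O)(=O)c3ccccc3)S(=O)(=O)c3ccccc3)c2)c(OC)c1 | intermediate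
12 | (E)-3-[4-[3-[9,9-bis(phenylsulfonyl)nonyl]-5-methoxyphenoxy]-3,5-dimethoxyphenyl]prop-2-enyl methyl carbonate | COC(=O)OC/C=C/c1cc(OC)c(Oc2cc(OC)cc(CCCCCCCCC(S(=O)(=O)c3ccccc3)S(=O)(=O)c3ccccc3)c2)c(OC)c1 | intermediate
13 | macrocyclic (E)-C-1=C-2 styrene, C-4(SO2Ph)2, OMe at A-3, B-2, B-6 | COc1cc2/C=C/CC(S(=O)(=O)c4ccccc4)(S(=O)(=O)c5ccccc5)CCCCCCCCc3cc(OC)cc(c3)Oc1c(OC)c2 | intermediate
14 | saturated macrocycle, C-4(SO2Ph)2, OMe at A-3, B-2, B-6 | COc1cc2CCCC(S(=O)(=O)c4ccccc4)(S(=O)(=O)c5ccccc5)CCCCCCCCc3cc(OC)cc(c3)Oc1c(OC)c2 | intermediate
15 | saturated macrocycle with one PhSO2 at C-4 (racemic), OMe at A-3, B-2, B-6 | COc1cc2CCCC(S(=O)(=O)c4ccccc4)CCCCCCCCc3cc(OC)cc(c3)Oc1c(OC)c2 | intermediate (not isolated)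
16 | sulfone-free macrocyclic trimethyl ether ((CH2)12 bridge, OMe at A-3, B-2, B-6) | COc1cc2CCCCCCCCCCCCc3cc(OC)cc(c3)Oc1c(OC)c2 | intermediate
17 | CNP0314249.0 (20-membered diaryl ether macrocycle, OH at A-3, B-2, B-6) | Oc1cc2cc(c1)Oc1c(O)cc(cc1O)CCCCCCCCCCCC2 | target

## Step count and risk

Total: 10 steps. Longest linear sequence: 9 steps (1, 2, 4, 5, 6, 7, 8, 9, 10). Step 3 is a one-step branch that joins at step 4.

**Step 7 (key step).** The most likely failure is intermolecular allylation outrunning ring closure, so that chains grow. A second possibility is capture of the allyl ligand by methoxide before the hindered carbon acid is deprotonated. The fallback makes the C-3–C-4 bond between two molecules and closes the ring at A-5–C-12 instead. It sets out from 4, together with 7 from step 3. Reduction with i-Bu2AlH gives the bromo cinnamyl alcohol F1, and ClCO2Me with pyridine gives its methyl carbonate F2. Allylation of 7 with F2 under Pd(PPh3)4 in concentrated THF, where no ring has to form, gives the acyclic quaternary bis-sulfone F3, which carries the aryl bromide and a terminal alkene. 9-BBN adds only to the terminal alkene and gives the alkylborane F4, which is not isolated. An intramolecular B-alkyl Suzuki–Miyaura coupling under syringe-pump dilution (PdCl2(dppf), aq. K3PO4, DMF–THF) then closes the same 20-membered ring. The fallback returns to the route at 13.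

**Step 1.** The most likely failure is slow transfer of the aryl group to the crowded, electron-poor copper phenoxide, so that protodeboronation and oxidative homocoupling of 2 use up the boronic acid. The fallback is a metal-free arylation with a diaryliodonium salt. It sets out from 1 and purchased 1-bromo-3-iodo-5-methoxybenzene. Oxidation of the iodide with mCPBA and TsOH, followed by 1,3,5-trimethoxybenzene, gives (3-bromo-5-methoxyphenyl)(2,4,6-trimethoxyphenyl)iodonium tosylate F5. The potassium phenoxide of 1 (K2CO3, MeCN, 50 °C) adds to trivalent iodine, and ligand coupling transfers the bromo-methoxyphenyl group, the electron-rich trimethoxyphenyl group being the non-transferred ligand. The fallback returns to the route at 3.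

**Step 4.** The most likely failure is interference by the bis-sulfone once the aqueous base has deprotonated it. The anion may bind palladium or be arylated at carbon, and the stalled alkylborane is then lost by protodeboronation. The fallback couples a chain without an acidic C–H and alkylates afterwards. It sets out from 4 and 6. 9-BBN adds to 6 to give 9-(8-bromooctyl)-9-borabicyclo[3.3.1]nonane F6, which is not isolated. Coupling with 4 under the palladium conditions of step 4 gives the 8-bromooctyl cinnamate F7, since a primary alkyl bromide is inert to PdCl2(dppf) at 60 °C. The sodium salt of 5 (NaH, DMF, NaI, 60 °C) then displaces the bromide. The fallback returns to the route at 10.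

**Step 5.** The most likely failure is loss of hydride to the acidic C-4–H followed by aggregation of the aluminium species, which would stall the reduction at the aldehyde; conjugate reduction of the cinnamate is a lesser risk. The fallback reduces the ester before the bis-sulfone is present. It sets out from 4. i-Bu2AlH gives the bromo cinnamyl alcohol F1 (the compound of the step 7 fallback). TBSCl with imidazole gives its silyl ether F8, which cannot be ionised by zerovalent palladium. Coupling of F8 with 9, made from 7 and 8 as in step 4, gives the silyl ether F9. Bu4NF buffered with AcOH removes the silyl group. The fallback returns to the route at 11.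

## Further compounds

F1 | step 7 | (E)-3-[4-(3-bromo-5-methoxyphenoxy)-3,5-dimethoxyphenyl]prop-2-en-1-ol | OC/C=C/c1cc(OC)c(Oc2cc(Br)cc(OC)c2)c(OC)c1
F2 | step 7 | (E)-3-[4-(3-bromo-5-methoxyphenoxy)-3,5-dimethoxyphenyl]prop-2-enyl methyl carbonate | COC(=O)OC/C=C/c1cc(OC)c(Oc2cc(Br)cc(OC)c2)c(OC)c1
F3 | step 7 | (E)-1-[4-(3-bromo-5-methoxyphenoxy)-3,5-dimethoxyphenyl]-4,4-bis(phenylsulfonyl)dodeca-1,11-diene | C=CCCCCCCC(C/C=C/c1cc(OC)c(Oc2cc(Br)cc(OC)c2)c(OC)c1)(S(=O)(=O)c1ccccc1)S(=O)(=O)c1ccccc1
F4 | step 7 | 9-BBN adduct of F3 at the terminal carbon (boron on C-12) | COc1cc(Br)cc(Oc2c(OC)cc(/C=C/CC(CCCCCCCCB3C4CCCC3CCC4)(S(=O)(=O)c3ccccc3)S(=O)(=O)c3ccccc3)cc2OC)c1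
F5 | step 1 | (3-bromo-5-methoxyphenyl)(2,4,6-trimethoxyphenyl)iodonium 4-methylbenzenesulfonate | COc1cc(Br)cc([I+]c2c(OC)cc(OC)cc2OC)c1.Cc1ccc(S(=O)(=O)[O-])cc1
F6 | step 4 | 9-(8-bromooctyl)-9-borabicyclo[3.3.1]nonane | BrCCCCCCCCB1C2CCCC1CCC2
F7 | step 4 | ethyl (E)-3-[4-[3-(8-bromooctyl)-5-methoxyphenoxy]-3,5-dimethoxyphenyl]prop-2-enoate | CCOC(=O)/C=C/c1cc(OC)c(Oc2cc(OC)cc(CCCCCCCCBr)c2)c(OC)c1
F8 | step 5 | tert-butyldimethylsilyl ether of F1 | CC(C)(C)[Si](C)(C)OC/C=C/c1cc(OC)c(Oc2cc(Br)cc(OC)c2)c(OC)c1
F9 | step 5 | tert-butyldimethylsilyl ether of 11 | CC(C)(C)[Si](C)(C)OC/C=C/c1cc(OC)c(Oc2cc(OC)cc(CCCCCCCCC(S(=O)(=O)c3ccccc3)S(=O)(=O)c3ccccc3)c2)c(OC)c1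
A1 | alternative 1 | macrocyclic phenol with Si(i-Pr)3 at A-2, OH at A-3, OMe at B-2 and B-6 | COc1cc2CCCCCCCCCCCCc3cc(O)c([Si](C(C)C)(C(C)C)C(C)C)c(c3)Oc1c(OC)c2
A2 | alternative 1 | 1-diazo-15-[3,5-dimethoxy-4-[(triisopropylsilyl)ethynyloxy]phenyl]-3-methylidenepentadecan-2-one | COc1cc(CCCCCCCCCCCCC(=C)C(=O)C=[N+]=[N-])cc(OC)c1OC#C[Si](C(C)C)(C(C)C)C(C)C
A3 | alternative 1 | macrocyclic phenol with OH at A-3, OMe at B-2 and B-6 | COc1cc2CCCCCCCCCCCCc3cc(O)cc(c3)Oc1c(OC)c2
A4 | alternative 2 | racemic macrocyclic 3-aryloxycyclohex-2-enone (ring A as dihydro ketone), OMe at B-2 and B-6 | COc1cc2CCCCCCCCCCCCC3CC(=O)C=C(C3)Oc1c(OC)c2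
A5 | alternative 2 | racemic 3-chloro-5-[12-(4-hydroxy-3,5-dimethoxyphenyl)dodecyl]cyclohex-2-en-1-one | COc1cc(CCCCCCCCCCCCC2CC(=O)C=C(Cl)C2)cc(OC)c1O
A6 | alternative 3 | macrocyclic diaryl ether with CHO at B-2 and B-6, OMe at A-3 | O=Cc1cc2CCCCCCCCCCCCc3cc(OC)cc(c3)Oc1c(C=O)c2
A7 | alternative 3 | 2-fluoro-5-[12-(3-hydroxy-5-methoxyphenyl)dodecyl]benzene-1,3-dicarbaldehyde | O=Cc1cc(CCCCCCCCCCCCc2cc(O)cc(OC)c2)cc(C=O)c1F
A8 | alternative 3 | macrocycle with OH at B-2 and B-6, OMe at A-3 | COc1cc2cc(c1)Oc1c(O)cc(cc1O)CCCCCCCCCCCC2
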